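**Plan**
1. Units: upper flavan = rings A (benzo), B (aryl), C (pyran) with O1, C2–C4; lower flavan = rings D (benzo), E (aryl), F (pyran); ring G = galloyl. Retrosynthetic cuts: twelve O-benzyl groups; C4–H (back to a C4 carbinol); O1–C2 of ring C (back to a ring-A phenol and a C2–C3 trans-epoxide); the galloyl ester; the C4–C8(D) bond (aryllithium + ketone); the chalcone epoxide (epoxidation, aldol).
2. Forward: rings D, E, F come ready-made from (−)-epigallocatechin (benzylated, 8-brominated, 3-O-silylated). Rings A and B are joined by a Claisen–Schmidt condensation and epoxidised. The two halves are united at the ketone carbon (future C4), the lower 3-OH is galloylated, and ring C is closed last.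
3. Enabling feature: C2 is benzylic to ring B and is the far end of a C2–C3 epoxide; O1 is the phenol oxygen of ring A, ortho to C4. C4 is doubly benzylic (rings A and D), so it can carry a helper hydroxyl that serves as the handle for the union, disfavours 5-exo closure at C3, and is later removed by ionisation.
4. Stereochemistry: upper C2/C3 from a Juliá–Colonna epoxidation (C3 kept, C2 inverted in the ring closure, hence 2,3-trans). C4 from hydride delivery anti to O3 on the cyclic C4 cation (3,4-cis, 4R). Lower C2/C3 from the chiral pool.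
5. End: one global hydrogenolysis.

Key step: step 10

Remark: 1, 5, 7 and 13 are taken as purchased; the carbinol carbon made in step 7 (later C4) is carried as both epimers (11, 12, 14, 15, 16) because step 11 makes it trigonal before it is set.

Step 1
Reactants: 1 (−)-epigallocatechin
Product: 2 (2R,3R)-5,7-bis(benzyloxy)-2-[3,4,5-tris(benzyloxy)phenyl]chroman-3-ol
Conditions: BnBr, K2CO3, DMF, −20 °C to rt
Reagents that add atoms: benzyl bromide, BrCc1ccccc1
Why: Williamson ether synthesis in which K2CO3 deprotonates only the five phenols, so the secondary 3-OH stays free, and the low starting temperature limits base-induced epimerisation at C2.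

Step 2
Reactants: 2 penta-O-benzyl-epigallocatechin
Product: 3 (2R,3R)-5,7-bis(benzyloxy)-8-bromo-2-[3,4,5-tris(benzyloxy)phenyl]chroman-3-ol
Conditions: NBS, CH2Cl2, −78 °C to 0 °C
Reagents that add atoms: N-bromosuccinimide, O=C1CCC(=O)N1Br
Why: Electrophilic aromatic bromination of the phloroglucinol-type ring D, which in O-benzylated flavan-3-ols takes place at C8, the carbon that must later carry the upper unit.

Step 3
Reactants: 3 8-bromide
Product: 4 tert-butyldimethylsilyl ether of 3 at O3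
Conditions: TBSCl, imidazole, DMF, rt
Reagents that add atoms: tert-butyldimethylsilyl chloride, CC(C)(C)[Si](C)(C)Cl
Why: Silylation of the only free hydroxyl gives an ether that tolerates tert-butyllithium and is removed later by fluoride without touching benzyl ethers.

Step 4
Reactants: 5 1-[4-(benzyloxy)-2-hydroxyphenyl]ethanone
Product: 6 1-[2-(allyloxy)-4-(benzyloxy)phenyl]ethanone
Conditions: allyl bromide, K2CO3, DMF, 60 °C
Reagents that add atoms: allyl bromide, C=CCBr
Why: Williamson etherification of the chelated phenol installs an allyl group that survives base, peroxide, aryllithium and fluoride and leaves under neutral catalysis by zerovalent palladium.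

Step 5
Reactants: 6 allyl ether; 7 3,4,5-tris(benzyloxy)benzaldehyde
Product: 8 (E)-1-[2-(allyloxy)-4-(benzyloxy)phenyl]-3-[3,4,5-tris(benzyloxy)phenyl]prop-2-en-1-one
Conditions: KOH, EtOH–THF, rt
Reagents that add atoms: none
Why: Claisen–Schmidt aldol condensation of a methyl ketone with a non-enolisable aldehyde, in which E1cB dehydration gives the E-enone.

Step 6
Reactants: 8 chalcone
Product: 9 [2-(allyloxy)-4-(benzyloxy)phenyl]{(2R,3S)-3-[3,4,5-tris(benzyloxy)phenyl]oxiran-2-yl}methanone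
Conditions: poly-L-leucine, urea–H2O2, DBU, THF, rt
Reagents that add atoms: hydrogen peroxide (from its urea adduct), OO
Why: Juliá–Colonna epoxidation (Weitz–Scheffer conjugate addition of hydroperoxide and ring closure on the helical peptide), in which the L-configured catalyst selects the enone face and should give the trans-(2R,3S) epoxide that holds the future C3 and, after inversion, C2; the allyl alkene is inert to the nucleophilic oxidant.

Step 7
Reactants: 4 silylated 8-bromide; 9 epoxy ketone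
Product: 11 tertiary carbinol joining both halves (both carbinol epimers), via aryllithium 10 (not isolated)
Conditions: 4, t-BuLi (2 equiv), THF, −78 °C; then 9, −78 to −40 °C; then H2O
Reagents that add atoms: none
Why: Bromine–lithium exchange fixes the nucleophilic site at C8 of ring D, and the aryllithium should add 1,2 to the chelated, non-enolisable epoxy ketone at low temperature faster than it opens the epoxide; the new carbinol centre needs no control.

Step 8
Reactants: 11 silylated carbinol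
Product: 12 carbinol with free 3-OH on ring F
Conditions: Bu4NF, AcOH, THF, rt
Reagents that add atoms: none
Why: Fluoride-induced desilylation, in which the buffered medium leaves the epoxide, the allyl ether and the acid-labile tertiary carbinol alone.

Step 9
Reactants: 12 diol; 13 3,4,5-tris(benzyloxy)benzoic acid
Product: 14 3,4,5-tris(benzyloxy)benzoate of 12 at O3 of ring F
Conditions: DCC, DMAP, CH2Cl2, rt
Reagents that add atoms: none
Why: Steglich esterification acylates the secondary alcohol while the tertiary diaryl carbinol is too hindered to react, and doing it now means that the hydroxyl freed in step 10 never has to be told apart from this one.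

Step 10
Reactants: 14 allyl-protected epoxy carbinol gallate
Product: 16 ring-C-closed 4-aryl-flavan-3,4-diol (new ring 2R,3R; 2,3-trans; both C4 epimers), via free phenol 15 (not isolated)
Conditions: Pd(PPh3)4 (cat.), morpholine, THF, rt; then Cs2CO3 (0.3 equiv), DMF, rt to 40 °C
Reagents that add atoms: none
Why: Zerovalent palladium transfers the allyl group to morpholine (Tsuji–Trost deallylation) and frees the ring-A phenol 15, whose caesium phenoxide O1 attacks the benzylic epoxide carbon C2 from the back in an intramolecular SN2 epoxide opening. The closest known reaction type is the phenoxide closure of 2'-hydroxychalcone epoxides to 3-hydroxyflavanones (the ring-forming event of the Algar–Flynn–Oyamada reaction) and of 2-hydroxyphenyl-substituted aryl epoxides to flavan-3-ols. Ring C closes in the 6-endo-tet mode, O1 bonding to the distal epoxide carbon. C2 is set by inversion of the (S)-configured epoxide carbon, which places ring B trans to O3, while C3 keeps its C–O bond and its configuration and the C4 carbinol centre is left as it is. The step needs 6-endo over 5-exo selectivity, which should follow from benzylic activation of C2 by ring B and from the fully substituted C4 carbinol next to the 5-exo terminus C3. O1 is the only free phenol because O7 of ring D is benzylated, and the basic aprotic medium spares the acid-labile carbinol and the galloyl ester.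

Step 11
Reactants: 16 4-aryl-flavan-3,4-diol
Product: 18 dodeca-O-benzyl ether of the target (upper unit 2R,3S,4R), via C4 carbenium ion 17 (not isolated)
Conditions: n-Bu3SnH, CF3CO2H, CH2Cl2, −20 to 0 °C
Reagents that add atoms: none
Why: Ionic hydrogenation of a tertiary, doubly benzylic alcohol, in which both carbinol epimers ionise to the same planar C4 cation stabilised by rings A and D and the tin hydride should deliver hydride to the face anti to the C3 oxygen (the face that nucleophiles take in 2,3-trans-flavan-4-yl cations), which leaves ring D cis to O3 and sets C4 as R.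

Step 12
Reactants: 18 protected target
Product: 19 robinetinidol-(4β→8)-epigallocatechin 3-O-gallate
Conditions: H2 (1 atm), Pd(OH)2/C, THF–MeOH–H2O, rt
Reagents that add atoms: none
Why: Catalytic hydrogenolysis of the twelve benzyl ethers, under which the ester, the C4–C8(D) bond and the two cyclic benzylic ethers should persist and no stereocentre is touched.

**Compound list**
1 | (−)-epigallocatechin, (2R,3R)-2-(3,4,5-trihydroxyphenyl)chromane-3,5,7-triol | O[C@@H]1Cc2c(O)cc(O)cc2O[C@@H]1c1cc(O)c(O)c(O)c1 | starting material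
2 | (2R,3R)-5,7-bis(benzyloxy)-2-[3,4,5-tris(benzyloxy)phenyl]chroman-3-ol | O[C@@H]1Cc2c(OCc3ccccc3)cc(OCc3ccccc3)cc2O[C@@H]1c1cc(OCc2ccccc2)c(OCc2ccccc2)c(OCc2ccccc2)c1 | intermediate
3 | (2R,3R)-5,7-bis(benzyloxy)-8-bromo-2-[3,4,5-tris(benzyloxy)phenyl]chroman-3-ol | O[C@@H]1Cc2c(OCc3ccccc3)cc(OCc3ccccc3)c(Br)c2O[C@@H]1c1cc(OCc2ccccc2)c(OCc2ccccc2)c(OCc2ccccc2)c1 | intermediate
4 | {[(2R,3R)-5,7-bis(benzyloxy)-8-bromo-2-[3,4,5-tris(benzyloxy)phenyl]chroman-3-yl]oxy}(tert-butyl)dimethylsilane | CC(C)(C)[Si](C)(C)O[C@@H]1Cc2c(OCc3ccccc3)cc(OCc3ccccc3)c(Br)c2O[C@@H]1c1cc(OCc2ccccc2)c(OCc2ccccc2)c(OCc2ccccc2)c1 | intermediate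
5 | 1-[4-(benzyloxy)-2-hydroxyphenyl]ethanone | CC(=O)c1ccc(OCc2ccccc2)cc1O | starting material
6 | 1-[2-(allyloxy)-4-(benzyloxy)phenyl]ethanone | CC(=O)c1ccc(OCc2ccccc2)cc1OCC=C | intermediate
7 | 3,4,5-tris(benzyloxy)benzaldehyde | O=Cc1cc(OCc2ccccc2)c(OCc2ccccc2)c(OCc2ccccc2)c1 | starting material
8 | (E)-1-[2-(allyloxy)-4-(benzyloxy)phenyl]-3-[3,4,5-tris(benzyloxy)phenyl]prop-2-en-1-one | O=C(/C=C/c1cc(OCc2ccccc2)c(OCc2ccccc2)c(OCc2ccccc2)c1)c1ccc(OCc2ccccc2)cc1OCC=C | intermediate
9 | [2-(allyloxy)-4-(benzyloxy)phenyl]{(2R,3S)-3-[3,4,5-tris(benzyloxy)phenyl]oxiran-2-yl}methanone | O=C(c1ccc(OCc2ccccc2)cc1OCC=C)[C@@H]1O[C@H]1c1cc(OCc2ccccc2)c(OCc2ccccc2)c(OCc2ccccc2)c1 | intermediate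
10 | 8-lithio analogue of 4 (aryllithium, not isolated) | CC(C)(C)[Si](C)(C)O[C@@H]1Cc2c(OCc3ccccc3)cc(OCc3ccccc3)c([Li])c2O[C@@H]1c1cc(OCc2ccccc2)c(OCc2ccccc2)c(OCc2ccccc2)c1 | intermediate
11 | [2-(allyloxy)-4-(benzyloxy)phenyl]{(2R,3R)-5,7-bis(benzyloxy)-3-[(tert-butyldimethylsilyl)oxy]-2-[3,4,5-tris(benzyloxy)phenyl]chroman-8-yl}{(2R,3S)-3-[3,4,5-tris(benzyloxy)phenyl]oxiran-2-yl}methanol, both carbinol epimers | CC(C)(C)[Si](C)(C)O[C@@H]1Cc2c(OCc3ccccc3)cc(OCc3ccccc3)c(C(O)(c4ccc(OCc3ccccc3)cc4OCC=C)[C@@H]5O[C@H]5c6cc(OCc3ccccc3)c(OCc3ccccc3)c(OCc3ccccc3)c6)c2O[C@@H]1c1cc(OCc2ccccc2)c(OCc2ccccc2)c(OCc2ccccc2)c1 | intermediate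
12 | (2R,3R)-8-{[2-(allyloxy)-4-(benzyloxy)phenyl](hydroxy){(2R,3S)-3-[3,4,5-tris(benzyloxy)phenyl]oxiran-2-yl}methyl}-5,7-bis(benzyloxy)-2-[3,4,5-tris(benzyloxy)phenyl]chroman-3-ol, both carbinol epimers | O[C@@H]1Cc2c(OCc3ccccc3)cc(OCc3ccccc3)c(C(O)(c4ccc(OCc3ccccc3)cc4OCC=C)[C@@H]5O[C@H]5c6cc(OCc3ccccc3)c(OCc3ccccc3)c(OCc3ccccc3)c6)c2O[C@@H]1c1cc(OCc2ccccc2)c(OCc2ccccc2)c(OCc2ccccc2)c1 | intermediate
13 | 3,4,5-tris(benzyloxy)benzoic acid | OC(=O)c1cc(OCc2ccccc2)c(OCc2ccccc2)c(OCc2ccccc2)c1 | starting material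
14 | (2R,3R)-8-{[2-(allyloxy)-4-(benzyloxy)phenyl](hydroxy){(2R,3S)-3-[3,4,5-tris(benzyloxy)phenyl]oxiran-2-yl}methyl}-5,7-bis(benzyloxy)-2-[3,4,5-tris(benzyloxy)phenyl]chroman-3-yl 3,4,5-tris(benzyloxy)benzoate, both carbinol epimers | O=C(O[C@@H]1Cc2c(OCc3ccccc3)cc(OCc3ccccc3)c(C(O)(c4ccc(OCc3ccccc3)cc4OCC=C)[C@@H]5O[C@H]5c6cc(OCc3ccccc3)c(OCc3ccccc3)c(OCc3ccccc3)c6)c2O[C@@H]1c1cc(OCc2ccccc2)c(OCc2ccccc2)c(OCc2ccccc2)c1)c1cc(OCc2ccccc2)c(OCc2ccccc2)c(OCc2ccccc2)c1 | intermediate
15 | analogue of 14 with a free 2-hydroxyl on ring A in place of the allyl ether (not isolated), both carbinol epimers | O=C(O[C@@H]1Cc2c(OCc3ccccc3)cc(OCc3ccccc3)c(C(O)(c4ccc(OCc3ccccc3)cc4O)[C@@H]5O[C@H]5c6cc(OCc3ccccc3)c(OCc3ccccc3)c(OCc3ccccc3)c6)c2O[C@@H]1c1cc(OCc2ccccc2)c(OCc2ccccc2)c(OCc2ccccc2)c1)c1cc(OCc2ccccc2)c(OCc2ccccc2)c(OCc2ccccc2)c1 | intermediate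
16 | (2R,3R)-5,7-bis(benzyloxy)-8-{(2R,3R)-7-(benzyloxy)-3,4-dihydroxy-2-[3,4,5-tris(benzyloxy)phenyl]chroman-4-yl}-2-[3,4,5-tris(benzyloxy)phenyl]chroman-3-yl 3,4,5-tris(benzyloxy)benzoate, ring B trans to O3, both C4 epimers | O=C(O[C@@H]1Cc2c(OCc3ccccc3)cc(OCc3ccccc3)c(C3(O)c4ccc(OCc5ccccc5)cc4O[C@H](c4cc(OCc5ccccc5)c(OCc5ccccc5)c(OCc5ccccc5)c4)[C@H]3O)c2O[C@@H]1c1cc(OCc2ccccc2)c(OCc2ccccc2)c(OCc2ccccc2)c1)c1cc(OCc2ccccc2)c(OCc2ccccc2)c(OCc2ccccc2)c1 | intermediate
17 | (2R,3S)-configured chroman-4-ylium ion formed from 16 by loss of the C4 hydroxyl (not isolated) | O=C(O[C@@H]1Cc2c(OCc3ccccc3)cc(OCc3ccccc3)c([C+]3c4ccc(OCc5ccccc5)cc4O[C@H](c4cc(OCc5ccccc5)c(OCc5ccccc5)c(OCc5ccccc5)c4)[C@H]3O)c2O[C@@H]1c1cc(OCc2ccccc2)c(OCc2ccccc2)c(OCc2ccccc2)c1)c1cc(OCc2ccccc2)c(OCc2ccccc2)c(OCc2ccccc2)c1 | intermediate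
18 | (2R,3R)-5,7-bis(benzyloxy)-8-{(2R,3S,4R)-7-(benzyloxy)-3-hydroxy-2-[3,4,5-tris(benzyloxy)phenyl]chroman-4-yl}-2-[3,4,5-tris(benzyloxy)phenyl]chroman-3-yl 3,4,5-tris(benzyloxy)benzoate | O=C(O[C@@H]1Cc2c(OCc3ccccc3)cc(OCc3ccccc3)c([C@H]3c4ccc(OCc5ccccc5)cc4O[C@H](c4cc(OCc5ccccc5)c(OCc5ccccc5)c(OCc5ccccc5)c4)[C@H]3O)c2O[C@@H]1c1cc(OCc2ccccc2)c(OCc2ccccc2)c(OCc2ccccc2)c1)c1cc(OCc2ccccc2)c(OCc2ccccc2)c(OCc2ccccc2)c1 | intermediate
19 | (2R,3R)-5,7-dihydroxy-8-[(2R,3S,4R)-3,7-dihydroxy-2-(3,4,5-trihydroxyphenyl)chroman-4-yl]-2-(3,4,5-trihydroxyphenyl)chroman-3-yl 3,4,5-trihydroxybenzoate | O=C(O[C@@H]1Cc2c(O)cc(O)c([C@H]3c4ccc(O)cc4O[C@H](c4cc(O)c(O)c(O)c4)[C@H]3O)c2O[C@@H]1c1cc(O)c(O)c(O)c1)c1cc(O)c(O)c(O)c1 | target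

**Totals**
Total steps: 12. Longest linear sequence: 9 steps (steps 1, 2, 3, 7, 8, 9, 10, 11, 12 from 1; equally steps 4, 5, 6, 7–12 from 5).

**Steps most likely to fail**

Step 11. Hydride may be delivered to the C4 cation from the O3 face (giving the 3,4-trans epimer), or H3 may shift from C3 to C4 in a pinacol-type rearrangement before the tin hydride arrives. The fallback sets out from 16 and comes back at 18, and it turns the shift into the stereo-defining event. Ionisation of 16 with BF3·OEt2 in CH2Cl2 at −40 °C without any hydride donor should let the axial H3, which lies trans to O3, migrate suprafacially to C4. This semipinacol rearrangement would give (2R,3R)-5,7-bis(benzyloxy)-8-{(2R,4R)-7-(benzyloxy)-3-oxo-2-[3,4,5-tris(benzyloxy)phenyl]chroman-4-yl}-2-[3,4,5-tris(benzyloxy)phenyl]chroman-3-yl 3,4,5-tris(benzyloxy)benzoate F1, with ring D on the face that O3 occupied. Reduction of the C3 ketone with NaBH4 in THF–MeOH at −40 °C should then take place from the face opposite the pseudoaxial ring D and return 18.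

Step 10. The phenoxide may open the epoxide at C3 in the 5-exo mode, or expel the C4 hydroxyl to a quinone methide, instead of closing ring C. The fallback sets out from 9, uses 4 and 13, and comes back at 16. It closes ring C before the union, at the ketone oxidation level where 6-endo closure of 2'-hydroxychalcone epoxides is the established course. Deallylation of 9 with Pd(PPh3)4 and morpholine followed by K2CO3 in DMF should give the dihydroflavonol (2R,3R)-7-(benzyloxy)-3-hydroxy-2-[3,4,5-tris(benzyloxy)phenyl]chroman-4-one F2. TBSOTf and 2,6-lutidine would give its 3-O-tert-butyldimethylsilyl ether F3. Aryllithium 10, made from 4 as in step 7, would add to the C4 ketone of F3 to give the bis-silylated 4-aryl-flavan-4-ol F4. Bu4NF would remove both silyl groups to give the triol F5. Steglich esterification with 13 should acylate the ring-F hydroxyl in preference to the upper one, which is neopentylic next to the fully substituted C4, and so return 16.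

Step 6. The epoxidation of the electron-rich, ortho-substituted chalcone may be slow and proceed with poor face selection. The fallback sets out from 6, uses 7, and comes back at 9. It builds the epoxide by C–C bond formation instead of enone oxidation. α-Chlorination of 6 through its lithium enolate (LiN(SiMe3)2, then TsCl, THF, −78 °C) would give 1-[2-(allyloxy)-4-(benzyloxy)phenyl]-2-chloroethanone F6. An asymmetric Darzens condensation of F6 with aldehyde 7 under phase-transfer catalysis should then give the trans-epoxy ketone 9. The catalyst would be a cinchona-alkaloid-derived quaternary ammonium salt of the pseudoenantiomeric series that leads to the (2R,3S) product, with LiOH in CH2Cl2 at 0 °C.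

**Further compounds**
F1 | step 11 | (2R,3R)-5,7-bis(benzyloxy)-8-{(2R,4R)-7-(benzyloxy)-3-oxo-2-[3,4,5-tris(benzyloxy)phenyl]chroman-4-yl}-2-[3,4,5-tris(benzyloxy)phenyl]chroman-3-yl 3,4,5-tris(benzyloxy)benzoate | O=C(O[C@@H]1Cc2c(OCc3ccccc3)cc(OCc3ccccc3)c([C@H]3c4ccc(OCc5ccccc5)cc4O[C@H](c4cc(OCc5ccccc5)c(OCc5ccccc5)c(OCc5ccccc5)c4)C3=O)c2O[C@@H]1c1cc(OCc2ccccc2)c(OCc2ccccc2)c(OCc2ccccc2)c1)c1cc(OCc2ccccc2)c(OCc2ccccc2)c(OCc2ccccc2)c1
F2 | step 10 | (2R,3R)-7-(benzyloxy)-3-hydroxy-2-[3,4,5-tris(benzyloxy)phenyl]chroman-4-one | O=C1c2ccc(OCc3ccccc3)cc2O[C@H](c2cc(OCc3ccccc3)c(OCc3ccccc3)c(OCc3ccccc3)c2)[C@H]1O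
F3 | step 10 | (2R,3R)-7-(benzyloxy)-3-[(tert-butyldimethylsilyl)oxy]-2-[3,4,5-tris(benzyloxy)phenyl]chroman-4-one | O=C1c2ccc(OCc3ccccc3)cc2O[C@H](c2cc(OCc3ccccc3)c(OCc3ccccc3)c(OCc3ccccc3)c2)[C@H]1O[Si](C)(C)C(C)(C)C
F4 | step 10 | (2R,3R)-7-(benzyloxy)-4-{(2R,3R)-5,7-bis(benzyloxy)-3-[(tert-butyldimethylsilyl)oxy]-2-[3,4,5-tris(benzyloxy)phenyl]chroman-8-yl}-3-[(tert-butyldimethylsilyl)oxy]-2-[3,4,5-tris(benzyloxy)phenyl]chroman-4-ol, both C4 epimers | CC(C)(C)[Si](C)(C)O[C@@H]1Cc2c(OCc3ccccc3)cc(OCc3ccccc3)c(C3(O)c4ccc(OCc5ccccc5)cc4O[C@H](c4cc(OCc5ccccc5)c(OCc5ccccc5)c(OCc5ccccc5)c4)[C@H]3O[Si](C)(C)C(C)(C)C)c2O[C@@H]1c1cc(OCc2ccccc2)c(OCc2ccccc2)c(OCc2ccccc2)c1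
F5 | step 10 | (2R,3R)-7-(benzyloxy)-4-{(2R,3R)-5,7-bis(benzyloxy)-3-hydroxy-2-[3,4,5-tris(benzyloxy)phenyl]chroman-8-yl}-2-[3,4,5-tris(benzyloxy)phenyl]chromane-3,4-diol, both C4 epimers | O[C@@H]1Cc2c(OCc3ccccc3)cc(OCc3ccccc3)c(C3(O)c4ccc(OCc5ccccc5)cc4O[C@H](c4cc(OCc5ccccc5)c(OCc5ccccc5)c(OCc5ccccc5)c4)[C@H]3O)c2O[C@@H]1c1cc(OCc2ccccc2)c(OCc2ccccc2)c(OCc2ccccc2)c1
F6 | step 6 | 1-[2-(allyloxy)-4-(benzyloxy)phenyl]-2-chloroethanone | O=C(CCl)c1ccc(OCc2ccccc2)cc1OCC=C
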